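**Assumption:** the SMILES is read as (7S,8R)‑erythro in the aryl‑glycerol chain and (2R,3S)‑trans in the dihydrobenzofuran; methyl (S)‑glycerate and (S)‑but‑3‑en‑2‑ol are the purchased chiral inputs. TBS = tert‑butyldimethylsilyl.

## Retrosynthetic overview

1. Target ⇐ tetra‑TBS ether. The dihydrofuran ring is the only ring made (all three arenes are bought) and is closed last by acid‑mediated benzylic C2–O etherification, trans set by C3.
2. C2–aryl bond ⇐ aryllithium from the complete erythro side‑chain bromide + a C3‑stereodefined 2‑hydroxy‑dihydrobenzofuran (lactol).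
3. Lactol ⇐ ozonolysis ⇐ aromatic Claisen [3,3] rearrangement of a vanillin (R)‑allylic ether, which forms the aryl–C3 bond with 1,3‑chirality transfer. Ether ⇐ Mitsunobu inversion of (S)‑but‑3‑en‑2‑ol, then cross‑metathesis.
4. Side chain ⇐ chelation‑controlled ketone reduction (C7 set by C8) ⇐ Weinreb ketone synthesis ⇐ Mitsunobu inversion of a methyl L‑glycerate derivative with 4‑bromo‑2,6‑dimethoxyphenol (C8 from the pool).

## Route

### Part A – erythro side‑chain aryl bromide

**Step 1**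
Reactants: **1** methyl (S)‑2,3‑dihydroxypropanoate (methyl L‑glycerate)
Product: **2** methyl (S)‑3‑(TBS‑oxy)‑2‑hydroxypropanoate
Conditions: TBSCl (1.05 eq), imidazole, CH2Cl2, −20 → 0 °C
Reagents that add atoms: TBSCl, CC(C)(C)[Si](C)(C)Cl
Why: Sterically controlled mono‑silylation of the primary hydroxyl; the stereocentre is untouched.

**Step 2**
Reactants: **2**; **3** 4‑bromo‑2,6‑dimethoxyphenol
Product: **4** methyl (R)‑2‑(4‑bromo‑2,6‑dimethoxyphenoxy)‑3‑(TBS‑oxy)propanoate
Conditions: PPh3, DIAD, THF, 0 °C → rt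
Reagents that add atoms: none
Why: Mitsunobu etherification of an α‑hydroxy ester is a clean SN2 with inversion (S → R), which installs the 8‑O‑4′ bond and the C8 configuration.

**Step 3**
Reactants: **4**
Product: **5** (R)‑2‑(4‑bromo‑2,6‑dimethoxyphenoxy)‑3‑(TBS‑oxy)‑N‑methoxy‑N‑methylpropanamide
Conditions: MeNH(OMe)·HCl, AlMe3, CH2Cl2, 0 °C → rt
Reagents that add atoms: N,O‑dimethylhydroxylamine hydrochloride, CNOC.Cl
Why: Weinreb aminolysis via the dimethylaluminium amide is non‑basic, so the α‑aryloxy centre is neither epimerised nor β‑eliminated.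

**Step 4**
Reactants: **6** 4‑bromo‑2‑methoxyphenol
Product: **7** (4‑bromo‑2‑methoxyphenoxy)(tert‑butyl)dimethylsilane
Conditions: TBSCl, imidazole, DMF, rt
Reagents that add atoms: TBSCl, CC(C)(C)[Si](C)(C)Cl
Why: Routine phenol silylation gives a Grignard‑compatible, fluoride‑removable protecting group.

**Step 5**
Reactants: **7**; **5**
Product: **8** (R)‑2‑(4‑bromo‑2,6‑dimethoxyphenoxy)‑3‑(TBS‑oxy)‑1‑[4‑(TBS‑oxy)‑3‑methoxyphenyl]propan‑1‑one
Conditions: **7**, Mg, THF (→ ArMgBr); then **5**, THF, 0 °C; pH 7 buffer quench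
Reagents that add atoms: none
Why: Weinreb ketone synthesis: the chelated tetrahedral intermediate stops over‑addition and keeps the α‑centre from enolising until quench, and the aryl bromide of **5** is inert to ArMgBr.

**Step 6**
Reactants: **8**
Product: **9** (1S,2R)‑2‑(4‑bromo‑2,6‑dimethoxyphenoxy)‑3‑(TBS‑oxy)‑1‑[4‑(TBS‑oxy)‑3‑methoxyphenyl]propan‑1‑ol (erythro)
Conditions: Zn(BH4)2, Et2O, −30 → 0 °C
Reagents that add atoms: none
Why: Cram‑chelate reduction: Zn bridges the carbonyl and the α‑aryloxy oxygen and hydride enters from the H‑face of C8, giving the anti (erythro) 7S alcohol from the 8R centre.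

**Step 7**
Reactants: **9**
Product: **10** 5‑bromo‑2‑{[(1S,2R)‑1,3‑bis(TBS‑oxy)‑1‑(4‑TBS‑oxy‑3‑methoxyphenyl)propan‑2‑yl]oxy}‑1,3‑dimethoxybenzene
Conditions: TBSOTf, 2,6‑lutidine, CH2Cl2, −20 → 0 °C
Reagents that add atoms: TBSOTf, CC(C)(C)[Si](C)(C)OS(=O)(=O)C(F)(F)F
Why: Silylation of the hindered benzylic alcohol makes it inert to t‑BuLi and much harder to ionise in the later acid step.

### Part B – C3‑stereodefined lactol

**Step 8**
Reactants: **11** vanillin; **12** (S)‑but‑3‑en‑2‑ol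
Product: **13** 4‑{[(2R)‑but‑3‑en‑2‑yl]oxy}‑3‑methoxybenzaldehyde
Conditions: PPh3, DIAD, THF, 0 °C → rt
Reagents that add atoms: none
Why: Mitsunobu etherification of the acidic phenol (pKa ≈ 7.4) is SN2 with inversion (S → R); the achiral SN2′ crotyl ether by‑product is removed by chromatography.

**Step 9**
Reactants: **13**
Product: **14** 2‑(4‑{[(2R)‑but‑3‑en‑2‑yl]oxy}‑3‑methoxyphenyl)‑1,3‑dioxolane
Conditions: ethylene glycol, HC(OEt)3, TsOH (2 mol %), CH2Cl2, rt
Reagents that add atoms: ethylene glycol, OCCO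
Why: Mild orthoformate‑driven acetalisation masks the aldehyde against the later aryllithium without ionising the allylic ether.

**Step 10**
Reactants: **14**; **15** allyloxy(tert‑butyl)dimethylsilane (4 eq)
Product: **16** 2‑[4‑({(2R,3E)‑5‑(TBS‑oxy)pent‑3‑en‑2‑yl}oxy)‑3‑methoxyphenyl]‑1,3‑dioxolane
Conditions: Hoveyda–Grubbs II (5 mol %), CH2Cl2, 40 °C; AgNO3–SiO2 chromatography if Z is present
Reagents that add atoms: none
Why: Olefin cross‑metathesis of an α‑branched allylic ether with a fast‑reacting terminal olefin is strongly E‑selective and does not touch the stereocentre.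

**Step 11 (key step)**
Reactants: **16**
Product: **17** 2‑{(2S,3E)‑1‑(TBS‑oxy)pent‑3‑en‑2‑yl}‑4‑(1,3‑dioxolan‑2‑yl)‑6‑methoxyphenol
Conditions: Eu(fod)3 (10 mol %), CHCl3, 60 °C
Reagents that add atoms: none
Why: Aromatic Claisen [3,3] rearrangement to the only free ortho position through a chair transition state with the methyl pseudo‑equatorial; suprafacial transfer converts the (R,E)‑ether into the (S)‑benzylic centre (C3 of the target).

**Step 12**
Reactants: **17**
Product: **18** (3S)‑3‑[(TBS‑oxy)methyl]‑5‑(1,3‑dioxolan‑2‑yl)‑7‑methoxy‑2,3‑dihydrobenzofuran‑2‑ol (anomer mixture)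
Conditions: O3, CH2Cl2/MeOH, pyridine, −78 °C (Sudan III end‑point); then Me2S
Reagents that add atoms: ozone, [O-][O+]=O
Why: Ozonolysis cleaves the propenyl group (losing acetaldehyde) far faster than it attacks the arene, and the α‑aryl aldehyde is trapped by the ortho phenol as a lactol, which protects C3 from enolisation.

### Part C – coupling, ring closure, deprotection

**Step 13**
Reactants: **10** (1.2 eq); **18**
Product: **19** 2‑[(2S)‑3‑(TBS‑oxy)‑1‑hydroxy‑1‑(4‑{[(1S,2R)‑1,3‑bis(TBS‑oxy)‑1‑(4‑TBS‑oxy‑3‑methoxyphenyl)propan‑2‑yl]oxy}‑3,5‑dimethoxyphenyl)propan‑2‑yl]‑4‑(1,3‑dioxolan‑2‑yl)‑6‑methoxyphenol (carbinol epimers)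
Conditions: **10**, t‑BuLi (2 eq), THF, −78 °C; then **18** pre‑treated with LiHMDS (1.0 eq), −78 → −40 °C; aq NH4Cl
Reagents that add atoms: none
Why: Br/Li exchange followed by 1,2‑addition to the ring‑opened lactol (phenoxide–aldehyde); the configuration of the new carbinol does not matter because it is erased in the next step.

**Step 14**
Reactants: **19**
Product: **20** (2R,3S)‑2‑(4‑{[(1S,2R)‑1,3‑bis(TBS‑oxy)‑1‑(4‑TBS‑oxy‑3‑methoxyphenyl)propan‑2‑yl]oxy}‑3,5‑dimethoxyphenyl)‑3‑[(TBS‑oxy)methyl]‑7‑methoxy‑2,3‑dihydrobenzofuran‑5‑carbaldehyde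
Conditions: TFA (10 eq), wet CH2Cl2, 0 °C, 30–60 min; NaHCO3 quench
Reagents that add atoms: water, O
Why: SN1 benzylic etherification: both carbinol epimers ionise to the same trialkoxybenzyl cation and 5‑exo capture by the phenol occurs anti to the C3 substituent, giving the trans (2R) ring; the same acid hydrolyses the dioxolane to the aldehyde, and any adventitious TBS loss is harmless because step 15 removes all silyl groups.

**Step 15**
Reactants: **20**
Product: **21** target, (2R,3S)‑2‑(4‑{[(1S,2R)‑1,3‑dihydroxy‑1‑(4‑hydroxy‑3‑methoxyphenyl)propan‑2‑yl]oxy}‑3,5‑dimethoxyphenyl)‑3‑(hydroxymethyl)‑7‑methoxy‑2,3‑dihydrobenzofuran‑5‑carbaldehyde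
Conditions: TBAF, AcOH (1:1, 6 eq), THF, 0 °C → rt
Reagents that add atoms: none
Why: Buffered fluoride desilylation removes all four TBS groups without acid or strong base, so the p‑hydroxybenzylic C7 centre and the aldehyde are preserved.

## Compound list

1 | methyl (S)‑2,3‑dihydroxypropanoate | COC(=O)[C@@H](O)CO | starting material
2 | methyl (S)‑3‑(TBS‑oxy)‑2‑hydroxypropanoate | COC(=O)[C@@H](O)CO[Si](C)(C)C(C)(C)C | intermediate
3 | 4‑bromo‑2,6‑dimethoxyphenol | COc1cc(Br)cc(OC)c1O | starting material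
4 | methyl (R)‑2‑(4‑bromo‑2,6‑dimethoxyphenoxy)‑3‑(TBS‑oxy)propanoate | COC(=O)[C@H](Oc1c(OC)cc(Br)cc1OC)CO[Si](C)(C)C(C)(C)C | intermediate
5 | (R)‑Weinreb amide of 4 | CON(C)C(=O)[C@H](Oc1c(OC)cc(Br)cc1OC)CO[Si](C)(C)C(C)(C)C | intermediate
6 | 4‑bromo‑2‑methoxyphenol | COc1cc(Br)ccc1O | starting material
7 | (4‑bromo‑2‑methoxyphenoxy)(tert‑butyl)dimethylsilane | COc1cc(Br)ccc1O[Si](C)(C)C(C)(C)C | intermediate
8 | (R)‑α‑aryloxy ketone | COc1cc(ccc1O[Si](C)(C)C(C)(C)C)C(=O)[C@H](Oc1c(OC)cc(Br)cc1OC)CO[Si](C)(C)C(C)(C)C | intermediate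
9 | (1S,2R)‑erythro alcohol | COc1cc(ccc1O[Si](C)(C)C(C)(C)C)[C@H](O)[C@@H](CO[Si](C)(C)C(C)(C)C)Oc1c(OC)cc(Br)cc1OC | intermediate
10 | (1S,2R)‑tris‑TBS aryl bromide | COc1cc(ccc1O[Si](C)(C)C(C)(C)C)[C@H](O[Si](C)(C)C(C)(C)C)[C@@H](CO[Si](C)(C)C(C)(C)C)Oc1c(OC)cc(Br)cc1OC | intermediate
11 | vanillin | COc1cc(C=O)ccc1O | starting material
12 | (S)‑but‑3‑en‑2‑ol | C[C@H](O)C=C | starting material
13 | 4‑{[(2R)‑but‑3‑en‑2‑yl]oxy}‑3‑methoxybenzaldehyde | C[C@@H](Oc1ccc(C=O)cc1OC)C=C | intermediate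
14 | dioxolane of 13 | C[C@@H](Oc1ccc(cc1OC)C1OCCO1)C=C | intermediate
15 | allyloxy(tert‑butyl)dimethylsilane | C=CCO[Si](C)(C)C(C)(C)C | starting material
16 | (R,E)‑allylic aryl ether | C[C@@H](Oc1ccc(cc1OC)C1OCCO1)/C=C/CO[Si](C)(C)C(C)(C)C | intermediate
17 | (S,E)‑Claisen phenol | COc1cc(C2OCCO2)cc([C@@H](CO[Si](C)(C)C(C)(C)C)/C=C/C)c1O | intermediate
18 | (3S)‑lactol | COc1cc(C2OCCO2)cc2c1OC(O)[C@@H]2CO[Si](C)(C)C(C)(C)C | intermediate
19 | coupled phenol‑diol (carbinol epimers) | COc1cc(C2OCCO2)cc([C@@H](CO[Si](C)(C)C(C)(C)C)C(O)c2cc(OC)c(O[C@H](CO[Si](C)(C)C(C)(C)C)[C@@H](O[Si](C)(C)C(C)(C)C)c3ccc(O[Si](C)(C)C(C)(C)C)c(OC)c3)c(OC)c2)c1O | intermediate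
20 | tetra‑TBS trans‑dihydrobenzofuran aldehyde | COc1cc([C@H](O[Si](C)(C)C(C)(C)C)[C@@H](CO[Si](C)(C)C(C)(C)C)Oc2c(OC)cc([C@@H]3Oc4c(OC)cc(C=O)cc4[C@H]3CO[Si](C)(C)C(C)(C)C)cc2OC)ccc1O[Si](C)(C)C(C)(C)C | intermediate
21 | CID53356209 | COc1cc([C@H](O)[C@@H](CO)Oc2c(OC)cc([C@@H]3Oc4c(OC)cc(C=O)cc4[C@H]3CO)cc2OC)ccc1O | target

## Summary

Total steps: 15. Longest linear sequence: 9 (steps 1, 2, 3, 5, 6, 7, 13, 14, 15).

Three steps most likely to fail:

1. **Step 11 (Claisen).** Chirality transfer erodes if any Z‑olefin survives step 10 or if the axial‑methyl chair competes; the wrong C3 enantiomer would surface later as a diastereomer of **19–21** that must be separated. Fallback: make the same aryl–C3 bond by anti‑SN2′ substitution instead. Use the aryl cuprate from MOM/acetal‑protected 5‑bromovanillin on the diethyl phosphate of (S,E)‑5‑(TBS‑oxy)pent‑3‑en‑2‑ol (from **12** + **15** by cross‑metathesis); MOM removal then gives **17**.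

2. **Step 13 (ArLi + lactol).** The opened α‑aryl‑β‑silyloxy aldehyde can enolise, β‑eliminate or dehydrate to the benzofuran under strongly basic conditions. Fallback: convert **10** to its pinacol boronate (Miyaura borylation) and add it to **18** under neutral Rh(I) catalysis ([Rh(cod)OH]2, aqueous dioxane), replacing the organolithium with a catalytic organoboron 1,2‑addition.

3. **Step 14 (acid ring closure).** TFA may also ionise C7–OTBS (epimerising the erythro unit), or the cation may eliminate to a stilbene and scramble C3. Fallback: change the fragment order. Add 4‑lithio‑2,6‑dimethoxyphenyl TBS ether to **18**, close the ring with acid on this robust substrate, free the syringyl phenol, then append the side chain (Mitsunobu with **2**, then the Weinreb / Grignard / Zn(BH4)2 sequence with the aldehyde re‑masked as its acetal).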